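**Retrosynthetic overview** (decahydroquinoline numbering N1, C2–C8a; side chain C1'–C8')
1. The C3 ester is made last-but-one by Mitsunobu inversion with (E)-oct-2-enoic acid; C2, C3, C4a and C8a all arise in one all-cis hydrogenation of a 5-alkyl-2-methyl-5,6,7,8-tetrahydroquinolin-3-ol, steered by C5 alone.
2. Ring B (as a pyridine) is cut at N1–C8a and N1–C2 to a 1,5-diketone and hydroxylamine.
3. The diketone is cut at C5–C1' and C4a–C4: cyclohex-2-en-1-one (ring A complete), the side-chain terminal alkene (used as its alkylzirconocene) and 3-silyloxybut-3-en-2-one (C4, C3 with its oxygen, C2, 2-CH3) are joined in one catalytic asymmetric conjugate addition / Mukaiyama–Michael operation.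
4. Enabling feature: in ring A, C5 is β and C4a is α to C8a, the carbon that carries N1. With C8a as a ketone, ring A is a cyclohex-2-enone whose β-carbon C5 accepts C1' and whose α-carbon C4a then picks up C4; N1 lies 1,5 between C8a and C2.
5. Ring order: ring A is purchased, ring B is closed aromatic (step 5) and saturated (step 6); C5' comes from (R)-2-propyloxirane.

Key step: step 4

Remark on the chemistry: the target is read as 2R,3S,4aR,5R,8aS,5'R with a cis ring fusion; H2, H4a, H5 and H8a lie on one face and H3 on the other. The sense of induction in step 4 is assigned by analogy; the ligand enantiomer that gives 5R is meant, and its mirror image would be used if the opposite sense were found.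

**Step 1**
Reactants: 1 (R)-2-propyloxirane; 2 allylmagnesium chloride
Product: 3 (R)-oct-7-en-4-ol
Conditions: CuI (5 mol%), THF, −30 to 0 °C; NH4Cl (aq)
Reagents that add atoms: none
Why: Copper-catalysed SN2 opening of a terminal epoxide by an allyl Grignard reagent occurs at the unsubstituted carbon, so the stereocenter of 1 becomes C5' unchanged.

**Step 2**
Reactants: 3 (R)-oct-7-en-4-ol
Product: 4 (R)-triisopropyl(oct-7-en-4-yloxy)silane
Conditions: TIPSOTf, 2,6-lutidine, CH2Cl2, 0 °C to rt; NaHCO3 (aq)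
Reagents that add atoms: triisopropylsilyl trifluoromethanesulfonate, CC(C)[Si](C(C)C)(C(C)C)OS(=O)(=O)C(F)(F)F
Why: Silylation of a secondary alcohol with a silyl triflate and a hindered base is routine, and the triisopropylsilyl ether is chosen because it contains no arene and should withstand Cp2ZrHCl, TiCl4, hot ethanolic hydroxylammonium chloride and hydrogenation in AcOH.

**Step 3**
Reactants: 5 butane-2,3-dione
Product: 6 3-[(tert-butyldimethylsilyl)oxy]but-3-en-2-one
Conditions: TBSOTf (1.0 equiv), Et3N, CH2Cl2, 0 °C; NaHCO3 (aq)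
Reagents that add atoms: tert-butyldimethylsilyl trifluoromethanesulfonate, CC(C)(C)[Si](C)(C)OS(=O)(=O)C(F)(F)F
Why: Mono-enol silylation of a 1,2-diketone with one equivalent of silyl triflate gives the 2-silyloxy enone, a Michael acceptor that carries C4, C3 with its oxygen, C2 and the C2 methyl group.

**Step 4**
Reactants: 4 (R)-triisopropyl(oct-7-en-4-yloxy)silane; 7 cyclohex-2-en-1-one; 6 3-[(tert-butyldimethylsilyl)oxy]but-3-en-2-one
Product: 10 (3R)-2-[2-(tert-butyldimethylsilyloxy)-3-oxobutyl]-3-[(5R)-5-(triisopropylsilyloxy)octyl]cyclohexan-1-one, via alkylzirconocene chloride 8 (not isolated), via trimethylsilyl enol ether 9 (not isolated)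
Conditions: 4, Cp2ZrHCl, CH2Cl2, rt; then 7, (CuOTf)2·C6H6 (5 mol%), BINOL-derived bis(1-phenylethyl)amine phosphoramidite (11 mol%, enantiomer giving 5R), Me3SiCl, Et2O, rt; solvent exchange to CH2Cl2; then 6, TiCl4, −78 °C; NaHCO3 (aq)
Reagents that add atoms: none
Why: Anti-Markovnikov hydrozirconation puts zirconium on the terminal carbon of 4, and the catalyst formed from (CuOTf)2·C6H6 and the phosphoramidite transfers this primary alkyl group to the β-carbon of 7 (future C5) while Me3SiCl traps the enolate as the regiodefined enol ether 9, which TiCl4 then engages through its α-carbon (future C4a) with the methylene terminus of 6. The closest known reaction types are the copper-catalysed asymmetric conjugate addition of alkene-derived alkylzirconocenes to cyclic enones and the Mukaiyama–Michael addition of cyclohexanone silyl enol ethers to enones, run here one after the other in one flask. No ring is closed in this step; it delivers the C8a/C2 1,5-dicarbonyl array on which ring B is closed by condensation in step 5. The new stereocenter C5 is set by the chiral ligand on copper through face selection on the enone, independent of the remote silyloxy center of 4, whereas C4a and the silyloxy carbon are formed as mixtures and need no control because both become sp2 in step 5. The selectivity the step needs is regiochemical, namely C–C bond formation at the more hindered C4a and not at C8, and it is secured because the conjugate addition itself places the enol ether double bond between C8a and C4a; 1,4- over 1,2-attack on 6 follows from its unsubstituted β-methylene.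

**Step 5**
Reactants: 10 (3R)-2-[2-(tert-butyldimethylsilyloxy)-3-oxobutyl]-3-[(5R)-5-(triisopropylsilyloxy)octyl]cyclohexan-1-one
Product: 12 (5R)-2-methyl-5-[(5R)-5-(triisopropylsilyloxy)octyl]-5,6,7,8-tetrahydroquinolin-3-ol, via pyridyl tert-butyldimethylsilyl ether 11 (not isolated)
Conditions: NH2OH·HCl, EtOH, 78 °C; then K2CO3, MeOH, rt
Reagents that add atoms: hydroxylamine hydrochloride, NO.Cl
Why: Condensation of a 1,5-diketone with hydroxylamine closes ring B as an N-hydroxy-1,4-dihydropyridine that aromatises by loss of water without an external oxidant (classical 1,5-diketone–hydroxylamine pyridine synthesis), the silyl group on the C3 oxygen blocking acyloin tautomerisation beforehand, and carbonate methanolysis then frees the phenolic oxygen while the alkyl triisopropylsilyl ether stays.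

**Step 6**
Reactants: 12 (5R)-2-methyl-5-[(5R)-5-(triisopropylsilyloxy)octyl]-5,6,7,8-tetrahydroquinolin-3-ol
Product: 13 (2R,3R,4aR,5R,8aS)-2-methyl-5-[(5R)-5-(triisopropylsilyloxy)octyl]decahydroquinolin-3-ol
Conditions: H2 (50 bar), Rh/Al2O3 (5 wt% Rh), AcOH, 40 °C; NaOH (aq) work-up
Reagents that add atoms: none
Why: Heterogeneous hydrogenation of a pyridine in acid adds all hydrogens to one face (all-cis piperidine, cis ring fusion), and the C5 chain, held pseudoaxial by allylic 1,3-strain with the peri C4–H, should shield its own face so that C2, C3, C4a and C8a receive hydrogen anti to it, rhodium being chosen to limit C3–O hydrogenolysis.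

**Step 7**
Reactants: 13 (2R,3R,4aR,5R,8aS)-2-methyl-5-[(5R)-5-(triisopropylsilyloxy)octyl]decahydroquinolin-3-ol
Product: 14 tert-butyl (2R,3R,4aR,5R,8aS)-3-hydroxy-2-methyl-5-[(5R)-5-(triisopropylsilyloxy)octyl]octahydroquinoline-1(2H)-carboxylate
Conditions: Boc2O, Et3N, CH2Cl2, 40 °C
Reagents that add atoms: di-tert-butyl dicarbonate, CC(C)(C)OC(=O)OC(=O)OC(C)(C)C
Why: Carbamoylation with Boc2O without an acylation catalyst is selective for the secondary amine over the secondary alcohol and masks N1 for the Mitsunobu step.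

**Step 8**
Reactants: 14 tert-butyl (2R,3R,4aR,5R,8aS)-3-hydroxy-2-methyl-5-[(5R)-5-(triisopropylsilyloxy)octyl]octahydroquinoline-1(2H)-carboxylate; 15 (E)-oct-2-enoic acid
Product: 16 tert-butyl (2R,3S,4aR,5R,8aS)-2-methyl-3-[(2E)-oct-2-enoyloxy]-5-[(5R)-5-(triisopropylsilyloxy)octyl]octahydroquinoline-1(2H)-carboxylate
Conditions: PPh3, DIAD, toluene, 0 °C to rt
Reagents that add atoms: none
Why: Mitsunobu esterification displaces the oxyphosphonium group by the carboxylate in an SN2 process, so C3 is inverted to the required 3S configuration (ester trans to the C2 methyl group) with the (E)-enoate untouched, and the endocyclic carbamate cannot participate because the derived cyclic carbamate would be a strained bridged ring.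

**Step 9**
Reactants: 16 tert-butyl (2R,3S,4aR,5R,8aS)-2-methyl-3-[(2E)-oct-2-enoyloxy]-5-[(5R)-5-(triisopropylsilyloxy)octyl]octahydroquinoline-1(2H)-carboxylate
Product: 18 (2R,3S,4aR,5R,8aS)-5-[(5R)-5-hydroxyoctyl]-2-methyldecahydroquinolin-3-yl (2E)-oct-2-enoate, via N-Boc hydroxy ester 17 (not isolated)
Conditions: HF·pyridine, pyridine, THF, 0 °C to rt; concentrate; then TFA, CH2Cl2, 0 °C; NaHCO3 (aq)
Reagents that add atoms: none
Why: Fluoride cleaves the triisopropylsilyl ether while N1 is still acylated, so that no O-to-N acyl shift can occur at that stage, and acidolysis of the tert-butyl carbamate then frees the amine as its salt, neither stage touching the enoate or a stereocenter.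

**Compound list**
1 | (R)-2-propyloxirane | CCC[C@@H]1CO1 | starting material
2 | allylmagnesium chloride | C=CC[Mg]Cl | starting material
3 | (R)-oct-7-en-4-ol | C=CCC[C@H](O)CCC | intermediate
4 | (R)-triisopropyl(oct-7-en-4-yloxy)silane | C=CCC[C@H](O[Si](C(C)C)(C(C)C)C(C)C)CCC | intermediate
5 | butane-2,3-dione | CC(=O)C(C)=O | starting material
6 | 3-[(tert-butyldimethylsilyl)oxy]but-3-en-2-one | CC(=O)C(=C)O[Si](C)(C)C(C)(C)C | intermediate
7 | cyclohex-2-en-1-one | O=C1C=CCCC1 | starting material
8 | chlorobis(cyclopentadienyl)[(5R)-5-(triisopropylsilyloxy)octyl]zirconium | Cl[Zr](C1C=CC=C1)(C1C=CC=C1)CCCC[C@H](O[Si](C(C)C)(C(C)C)C(C)C)CCC | intermediate (not isolated)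
9 | trimethyl({(3R)-3-[(5R)-5-(triisopropylsilyloxy)octyl]cyclohex-1-en-1-yl}oxy)silane | C[Si](C)(C)OC1=C[C@H](CCCC[C@H](O[Si](C(C)C)(C(C)C)C(C)C)CCC)CCC1 | intermediate (not isolated)
10 | (3R)-2-[2-(tert-butyldimethylsilyloxy)-3-oxobutyl]-3-[(5R)-5-(triisopropylsilyloxy)octyl]cyclohexan-1-one (ring C2 and the silyloxy carbon as mixtures) | CC(=O)C(O[Si](C)(C)C(C)(C)C)CC1C(=O)CCC[C@H]1CCCC[C@H](O[Si](C(C)C)(C(C)C)C(C)C)CCC | intermediate
11 | (5R)-3-(tert-butyldimethylsilyloxy)-2-methyl-5-[(5R)-5-(triisopropylsilyloxy)octyl]-5,6,7,8-tetrahydroquinoline | Cc1nc2CCC[C@@H](CCCC[C@H](O[Si](C(C)C)(C(C)C)C(C)C)CCC)c2cc1O[Si](C)(C)C(C)(C)C | intermediate (not isolated)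
12 | (5R)-2-methyl-5-[(5R)-5-(triisopropylsilyloxy)octyl]-5,6,7,8-tetrahydroquinolin-3-ol | Cc1nc2CCC[C@@H](CCCC[C@H](O[Si](C(C)C)(C(C)C)C(C)C)CCC)c2cc1O | intermediate
13 | (2R,3R,4aR,5R,8aS)-2-methyl-5-[(5R)-5-(triisopropylsilyloxy)octyl]decahydroquinolin-3-ol | O[C@@H]1C[C@@H]2[C@H](CCCC[C@H](O[Si](C(C)C)(C(C)C)C(C)C)CCC)CCC[C@@H]2N[C@@H]1C | intermediate
14 | tert-butyl (2R,3R,4aR,5R,8aS)-3-hydroxy-2-methyl-5-[(5R)-5-(triisopropylsilyloxy)octyl]octahydroquinoline-1(2H)-carboxylate | O[C@@H]1C[C@@H]2[C@H](CCCC[C@H](O[Si](C(C)C)(C(C)C)C(C)C)CCC)CCC[C@@H]2N(C(=O)OC(C)(C)C)[C@@H]1C | intermediate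
15 | (E)-oct-2-enoic acid | CCCCC/C=C/C(=O)O | starting material
16 | tert-butyl (2R,3S,4aR,5R,8aS)-2-methyl-3-[(2E)-oct-2-enoyloxy]-5-[(5R)-5-(triisopropylsilyloxy)octyl]octahydroquinoline-1(2H)-carboxylate | CCCCC/C=C/C(=O)O[C@H]1C[C@@H]2[C@H](CCCC[C@H](O[Si](C(C)C)(C(C)C)C(C)C)CCC)CCC[C@@H]2N(C(=O)OC(C)(C)C)[C@@H]1C | intermediate
17 | tert-butyl (2R,3S,4aR,5R,8aS)-5-[(5R)-5-hydroxyoctyl]-2-methyl-3-[(2E)-oct-2-enoyloxy]octahydroquinoline-1(2H)-carboxylate | CCCCC/C=C/C(=O)O[C@H]1C[C@@H]2[C@H](CCCC[C@H](O)CCC)CCC[C@@H]2N(C(=O)OC(C)(C)C)[C@@H]1C | intermediate (not isolated)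
18 | (2R,3S,4aR,5R,8aS)-5-[(5R)-5-hydroxyoctyl]-2-methyldecahydroquinolin-3-yl (2E)-oct-2-enoate | CCCCC/C=C/C(=O)O[C@H]1C[C@@H]2[C@H](CCCC[C@H](O)CCC)CCC[C@@H]2N[C@@H]1C | target

**Totals**
Total step count: 9. Longest linear sequence: 8 steps (1, 2, 4, 5, 6, 7, 8, 9); step 3 is a one-step side branch.

**Steps most likely to fail**

Step 4. The second stage may not take place in the flask: the enol ether may be protodesilylated by adventitious acid, or the silyloxy enone may be consumed by residual alkylzirconium and copper. Only the untrapped 3-alkylcyclohexanone would then be returned, and its later enolisation would not be regioselective. The fallback sets out from 9 and comes back at 12.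
- Commercial 1-(benzyloxy)propan-2-one and N,N-dimethylformamide dimethyl acetal (90 °C) give the enaminone 3-(benzyloxy)-4-(dimethylamino)but-3-en-2-one F1.
- The conjugate addition is worked up without water and 9 is isolated; MeLi (THF, 0 °C) converts it into the regiodefined lithium enolate F2.
- F2 should add to F1 with loss of dimethylamine to give the ene-dione F3.
- NH4OAc in AcOH at 80 °C should close ring B directly at the pyridine oxidation level to the benzyl ether (5R)-3-(benzyloxy)-2-methyl-5-[(5R)-5-(triisopropylsilyloxy)octyl]-5,6,7,8-tetrahydroquinoline F4.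
- Hydrogenolysis (H2, Pd/C, EtOH) returns to the route at 12.

Step 6. Face discrimination by the C5 chain on the metal surface may be poor, enamine intermediates may desorb and re-adsorb to give trans-fused material, and the C3–O bond may be hydrogenolysed. The fallback replaces substrate control on a surface by catalyst control on an activated pyridinium salt; it sets out from 12 and comes back at 13.
- O-benzylation (BnBr, K2CO3, acetone) gives the benzyl ether F4 already described.
- Further BnBr in MeCN at 80 °C gives the N-benzylpyridinium bromide F5.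
- Homogeneous hydrogenation ([Ir(cod)Cl]2, an axially chiral bisphosphine such as SegPhos in the enantiomer matched to C5, H2 40 bar, THF/CH2Cl2) should give the all-cis N,O-dibenzyl decahydroquinoline F6.
- Hydrogenolysis of both benzyl groups (H2, Pd(OH)2/C, EtOH, AcOH) returns to 13.

Step 8. The activated alcohol may eliminate toward the enecarbamate, or the flanked C3 may not be displaced at all. The fallback separates inversion from acylation and uses a small, weakly basic oxygen nucleophile; it sets out from 14 and comes back at 16.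
- Tf2O and pyridine (CH2Cl2, −20 °C) give the triflate F7.
- Tetrabutylammonium nitrite in DMF at rt (Lattrell–Dax inversion) should give the nitrite ester F8, which aqueous work-up hydrolyses to the inverted N-Boc (3S)-alcohol F9.
- Steglich esterification with 15 (EDC·HCl, DMAP, CH2Cl2) gives 16 with retention.

**Further compounds**
F1 | step 4 | 3-(benzyloxy)-4-(dimethylamino)but-3-en-2-one | CC(=O)C(OCc1ccccc1)=CN(C)C
F2 | step 4 | lithium (3R)-3-[(5R)-5-(triisopropylsilyloxy)octyl]cyclohex-1-en-1-olate | [Li]OC1=C[C@H](CCCC[C@H](O[Si](C(C)C)(C(C)C)C(C)C)CCC)CCC1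
F3 | step 4 | (3R)-2-[2-(benzyloxy)-3-oxobut-1-en-1-yl]-3-[(5R)-5-(triisopropylsilyloxy)octyl]cyclohexan-1-one | CC(=O)C(OCc1ccccc1)=CC1C(=O)CCC[C@H]1CCCC[C@H](O[Si](C(C)C)(C(C)C)C(C)C)CCC
F4 | step 4 | (5R)-3-(benzyloxy)-2-methyl-5-[(5R)-5-(triisopropylsilyloxy)octyl]-5,6,7,8-tetrahydroquinoline | Cc1nc2CCC[C@@H](CCCC[C@H](O[Si](C(C)C)(C(C)C)C(C)C)CCC)c2cc1OCc1ccccc1
F5 | step 6 | (5R)-1-benzyl-3-(benzyloxy)-2-methyl-5-[(5R)-5-(triisopropylsilyloxy)octyl]-5,6,7,8-tetrahydroquinolin-1-ium bromide | Cc1c(OCc2ccccc2)cc2c([n+]1Cc1ccccc1)CCC[C@H]2CCCC[C@H](O[Si](C(C)C)(C(C)C)C(C)C)CCC.[Br-]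
F6 | step 6 | (2R,3R,4aR,5R,8aS)-1-benzyl-3-(benzyloxy)-2-methyl-5-[(5R)-5-(triisopropylsilyloxy)octyl]decahydroquinoline | c1ccccc1CO[C@@H]1C[C@@H]2[C@H](CCCC[C@H](O[Si](C(C)C)(C(C)C)C(C)C)CCC)CCC[C@@H]2N(Cc2ccccc2)[C@@H]1C
F7 | step 8 | tert-butyl (2R,3R,4aR,5R,8aS)-2-methyl-3-(trifluoromethanesulfonyloxy)-5-[(5R)-5-(triisopropylsilyloxy)octyl]octahydroquinoline-1(2H)-carboxylate | FC(F)(F)S(=O)(=O)O[C@@H]1C[C@@H]2[C@H](CCCC[C@H](O[Si](C(C)C)(C(C)C)C(C)C)CCC)CCC[C@@H]2N(C(=O)OC(C)(C)C)[C@@H]1C
F8 | step 8 | tert-butyl (2R,3S,4aR,5R,8aS)-2-methyl-3-(nitrosooxy)-5-[(5R)-5-(triisopropylsilyloxy)octyl]octahydroquinoline-1(2H)-carboxylate | O=NO[C@H]1C[C@@H]2[C@H](CCCC[C@H](O[Si](C(C)C)(C(C)C)C(C)C)CCC)CCC[C@@H]2N(C(=O)OC(C)(C)C)[C@@H]1C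
F9 | step 8 | tert-butyl (2R,3S,4aR,5R,8aS)-3-hydroxy-2-methyl-5-[(5R)-5-(triisopropylsilyloxy)octyl]octahydroquinoline-1(2H)-carboxylate | O[C@H]1C[C@@H]2[C@H](CCCC[C@H](O[Si](C(C)C)(C(C)C)C(C)C)CCC)CCC[C@@H]2N(C(=O)OC(C)(C)C)[C@@H]1C
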